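Two clocks run in grey.

| flask | starting material | first nucleophile | second nucleophile | capture agent | temperature | remark | time |
|---|---|---|---|---|---|---|---|
| south-west | 0.050 M | 0.055 M | 0.0525 M | 2.5 mM | 15 °C | run made earlier |  |
| west | 0.050 M | 0.055 M | 0.0525 M | 1.2 mM | 26 °C | run made earlier |  |
| north | 0.050 M | 0.055 M | 0.0525 M | 1.9 mM | 15 °C | run made earlier |  |
| grey | 0.050 M | 0.0550 M | 0.0525 M (fed, over 4.0 d) | 2.50 mM | 20 °C | all else is in the flask from the start; the feed brings no volume worth counting | 6.0 d |
| green | 0.050 M | 0.0550 M | 0.0525 M | 2.50 mM |  | everything together at the start at 0 °C, warmed to 20 °C at 4.0 d | 6.0 d |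
| teal | 0.050 M | 0.0550 M | 0.0525 M | 2.50 mM | 20 °C | everything together at the start | 6.0 d |
| amber | 0.050 M (fed, over 25 h) | 0.0550 M | 0.0525 M | 2.50 mM | 20 °C | all else is in the flask from the start; the feed brings no volume worth counting | 6.0 d |
| red | 0.050 M | 0.0550 M | 0.0525 M (fed, over 4.0 d) | 2.50 mM |  | the addition at 0 °C, then warmed to 20 °C; the feed brings no volume worth counting | 6.0 d |

| run | time / d | target / % | other capture product / % |
|---|---|---|---|
| south-west | 0.625 | 4 | 27 |
| south-west | 1.25 | 12 | 41 |
| south-west | 2.00 | 13 | 50 |
| south-west | 3.00 | 18 | 55 |
| south-west | 4.00 | 17 | 56 |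
| west | 1.04 | 19 | 46 |
| west | 2.08 | 21 | 43 |
| west | 3.00 | 21 | 46 |
| west | 4.00 | 21 | 46 |
| west | 5.00 | 21 | 44 |
| north | 1.04 | 14 | 38 |
| north | 2.08 | 14 | 46 |
| north | 3.00 | 19 | 54 |
| north | 4.00 | 21 | 57 |
| north | 5.00 | 17 | 57 |

(standard deviation of a reading: 2 percentage points)

1. which flask leads in share of target in target plus other capture product ("all alike" within 1.5 percentage points) (grey / green / teal / amber / red / all alike)
2. share of target in target plus other capture product at the end, grey
3. share of target in target plus other capture product at the end, green
4. share of target in target plus other capture product at the end, teal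
5. share of target in target plus other capture product at the end, amber
6. share of target in target plus other capture product at the end, red

Starting material opens on one clock, and second nucleophile arrives on the other. The south-west products reach a fraction 0.726 of their last reading at 1.25 d, so the opening constant reads 1.04 d⁻¹. The west products already stand at a fraction 0.970 of their later sum at 1.04 d, which reads 3.38 d⁻¹, a rough value under the scatter.

Interpolating in logarithms gives 0.851 for grey: this is the lead, the common logarithm of opening constant times feed time. Under grey's steady feed, one opening lifetime passes with a fraction 0.141 of the second nucleophile delivered. For grey alone, as a rough estimate, I add the lead to the log odds of target over other capture product, the selectivity.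

Those log odds, interpolated from the last readings, are −0.428 with everything together. My reckoning therefore gives teal 27.2% and, since the opening outruns the feed, grey 72.6%. Amber should match teal. Red's lead at 0 °C is only −0.0825, far less than grey's, so red should sit close to teal.

The forecast chose grey, saying “Grey starves the second nucleophile”: grey 72%, green 21%, teal 27.3%, amber 27.3%, red 30%.

The flasks give grey 74.7%, green 25.3%, teal 27.8%, amber 27.8% and red 29.3%, with grey ahead of the others.

    open intermediate + capture agent → trapped intermediate (k = 0.0541 M⁻¹ min⁻¹, Ea = 60.0 kJ mol⁻¹)
    target ⇌ isomer of the product (K = 0.353, k = 0.00745 min⁻¹, Ea = 92.0 kJ mol⁻¹, ΔH = −9.00 kJ mol⁻¹)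
    open intermediate → solvolysis product (k = 0.0397 min⁻¹, Ea = 88.0 kJ mol⁻¹)
    starting material → open intermediate (k = 0.00149 min⁻¹, Ea = 107 kJ mol⁻¹)
    second nucleophile + open intermediate → other capture product (k = 2.59 M⁻¹ min⁻¹, Ea = 42.0 kJ mol⁻¹)
    first nucleophile + open intermediate → target (k = 1.07 M⁻¹ min⁻¹, Ea = 65.0 kJ mol⁻¹)
    (constants at 20 °C)

Grey run at −5 °C takes the same reckoning, with all amounts and the time held. Carried down beyond the runs, the two read constants give a lead of −0.316, below zero where grey's stood at 0.851, and a lead below zero puts the feed ahead of the opening. That colder flask gives a share of 21.2%, far under grey's 74.7%, with other capture product at 12.9% of the charge. Starting material still holds 80.7% of the charge at 6.00 d.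

The earlier runs and the new flask are calculated with made-up constants.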